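**Retrosynthetic overview**

1. Ring A carries oxygen on C5, C7 and C8a in the alternating pattern of a folded poly-β-carbonyl chain, with extra methoxy groups on C6, C8 and C3. The nine carbons C8a–C8–C7–C6–C5–C4a–C4–C3–C2 are therefore drawn out as one open chain that ends in the phenyl ketone of ring B.
2. Last disconnection: the 5-O-methyl group, installed by methylation of the chelated phenol of a 5-hydroxyflavone.
3. Key disconnection: C4a–C8a (Claisen attack of the central carbon of a 1,3,5-trione on a methyl ester carbon, ring A first) and O1–C2 (cyclodehydration, ring C second). C7 travels as a dimethyl ketal that loses methanol on aromatisation.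
4. The chain is cut at C5–C4a into a symmetric diester, dimethyl 2,3,3,4-tetramethoxyglutarate (from dimethyl 3-oxoglutarate by double diazo transfer, double O–H insertion into methanol and ketalisation), and the dianion of 2-methoxy-1-phenylbutane-1,3-dione (from 2-methoxyacetophenone and ethyl acetate).

Key step: step 6

Remark on the chemistry: flavone numbering is used for the target and for 10–13, chain numbering (C1–C9) for 9; compounds 3, 4 and 9 are carried as diastereomer mixtures and 7 as the racemate, because every sp3 stereocentre is erased in step 6.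

**Route**

Step 1
Reactants: 1 dimethyl 3-oxopentanedioate
Product: 2 dimethyl 2,4-bis(diazo)-3-oxopentanedioate
Conditions: 4-acetamidobenzenesulfonyl azide (2.2 equiv), Et3N, MeCN, 0 °C to rt
Reagents that add atoms: 4-acetamidobenzenesulfonyl azide, CC(=O)Nc1ccc(cc1)S(=O)(=O)N=[N+]=[N-]
Why: Regitz diazo transfer, since each methylene of 1 lies between a ketone and an ester and should be deprotonated by Et3N and take a diazo group from the sulfonyl azide.

Step 2
Reactants: 2 dimethyl 2,4-bis(diazo)-3-oxopentanedioate
Product: 3 dimethyl 2,4-dimethoxy-3-oxopentanedioate (mixture of diastereomers)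
Conditions: Rh2(OAc)4 (2 mol %), MeOH/CH2Cl2, 40 °C, slow addition of 2
Reagents that add atoms: methanol, CO
Why: Rhodium-carbenoid O–H insertion at both diazo carbons, which in a methanol-rich medium should outrun Wolff rearrangement and carbenoid–diazo coupling; the two new stereocentres are uncontrolled and are erased later.

Step 3
Reactants: 3 dimethyl 2,4-dimethoxy-3-oxopentanedioate
Product: 4 dimethyl 2,3,3,4-tetramethoxypentanedioate (mixture of diastereomers)
Conditions: HC(OMe)3, MeOH, H2SO4 (cat.), 50 °C; NaOMe quench before concentration
Reagents that add atoms: trimethyl orthoformate, COC(OC)OC; methanol, CO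
Why: Acid-catalysed ketalisation with the orthoester as water scavenger, in which the electron-poor ketone readily forms the hemiketal and the basic quench should prevent loss of methanol to an enol ether.

Step 4
Reactants: 5 2-methoxy-1-phenylethanone; 6 ethyl acetate (3 equiv)
Product: 7 2-methoxy-1-phenylbutane-1,3-dione (racemic)
Conditions: NaH (2.2 equiv), THF, reflux; aq. HCl
Reagents that add atoms: none
Why: Crossed Claisen condensation, in which the sodium enolate of 5 (its only enolisable carbon is the methoxy-bearing CH2) is acetylated by ethyl acetate and the equilibrium is pulled forward by deprotonation of the 1,3-diketone.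

Step 5
Reactants: 7 2-methoxy-1-phenylbutane-1,3-dione; 4 dimethyl 2,3,3,4-tetramethoxypentanedioate (2 equiv)
Product: 9 methyl 2,3,3,4,8-pentamethoxy-5,7,9-trioxo-9-phenylnonanoate (mixture of diastereomers), via dilithium dienolate 8 (not isolated)
Conditions: LiN(iPr)2 (2.05 equiv), THF, −78 to 0 °C; then cannulated into 4, THF, −78 °C; AcOH quench at −78 °C
Reagents that add atoms: none
Why: Hauser–Harris acylation of a 1,3-diketone dianion, in which the terminal carbon of 8 attacks one of the two equivalent α-methoxy-activated ester groups of 4, excess 4 suppresses double acylation, and, because the acidic product quenches a second equivalent of 8, half of 7 is returned for recycling.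

Step 6
Reactants: 9 methyl 2,3,3,4,8-pentamethoxy-5,7,9-trioxo-9-phenylnonanoate
Product: 12 5-hydroxy-3,6,7,8-tetramethoxyflavone, via cyclohexanedione ketal 10 (not isolated), via dihydroxyaryl diketone 11 (not isolated)
Conditions: NaOMe (3.5 equiv), MeOH, 0 to 40 °C; then HCl (3 M in MeOH) to pH 1, 60 °C
Reagents that add atoms: none
Why: Proposed new method: excess methoxide should hold the 5,7,9-trione of 9 as its dienolate, in which no ketone is left as an aldol acceptor, and the central chain carbon C6 (the future C4a) then attacks the α-methoxy-activated ester carbon C1 (the future C8a) in a Claisen closure of ring A (6-exo-trig) that is made irreversible by deprotonation of the acidic 2-acylcyclohexane-1,3-dione 10. The closest known reaction type is the base-induced Claisen cyclisation of 3,5,7-triketo esters to acylphloroglucinols, from which this case differs in the ketal carbon and the two methoxy-bearing sp3 carbons inside the forming ring. Methanolic HCl then ionises the ketal of 10, loss of methanol and enolisation of the two ring ketones give the arene 11, and one of its two equivalent phenolic hydroxyls adds to the benzoyl carbonyl (6-exo-trig, O1–C2) and water is lost to close ring C, as in the acid cyclodehydration of o-hydroxyaryl 1,3-diketones. No stereocentre is formed, and the three of 9 are erased. The step needs C-acylation at C4a to beat aldol closure, retro-Claisen cleavage and loss of methoxide from the ketal: the ketal leaves the ester carbon as the only electrophile within six-ring reach of C6, and in NaOMe/MeOH both ester exchange and any elimination and re-addition of methanol at the ketal are degenerate. The symmetry of 11 makes the direction of the O-cyclisation irrelevant.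

Step 7
Reactants: 12 5-hydroxy-3,6,7,8-tetramethoxyflavone
Product: 13 3,5,6,7,8-pentamethoxyflavone
Conditions: Me2SO4 (excess), K2CO3, acetone, reflux
Reagents that add atoms: dimethyl sulfate, COS(=O)(=O)OC
Why: Williamson O-methylation of the hydrogen-bonded 5-hydroxyl, which needs the forcing conditions (excess reagent, prolonged reflux) that are standard for 5-hydroxyflavones.

**Compound list**

1 | dimethyl 3-oxopentanedioate (dimethyl 3-oxoglutarate) | COC(=O)CC(=O)CC(=O)OC | starting material
2 | dimethyl 2,4-bis(diazo)-3-oxopentanedioate | COC(=O)C(=[N+]=[N-])C(=O)C(=[N+]=[N-])C(=O)OC | intermediate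
3 | dimethyl 2,4-dimethoxy-3-oxopentanedioate (mixture of diastereomers) | COC(=O)C(OC)C(=O)C(OC)C(=O)OC | intermediate
4 | dimethyl 2,3,3,4-tetramethoxypentanedioate (mixture of diastereomers) | COC(=O)C(OC)C(OC)(OC)C(OC)C(=O)OC | intermediate
5 | 2-methoxy-1-phenylethanone | COCC(=O)c1ccccc1 | starting material
6 | ethyl acetate | CCOC(C)=O | starting material
7 | 2-methoxy-1-phenylbutane-1,3-dione (racemic) | CC(=O)C(OC)C(=O)c1ccccc1 | intermediate
8 | dilithium dienolate of 7 (formed in the flask, not isolated) | [Li+].[Li+].C=C([O-])C(OC)=C([O-])c1ccccc1 | intermediate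
9 | methyl 2,3,3,4,8-pentamethoxy-5,7,9-trioxo-9-phenylnonanoate (mixture of diastereomers) | COC(=O)C(OC)C(OC)(OC)C(OC)C(=O)CC(=O)C(OC)C(=O)c1ccccc1 | intermediate
10 | 4,5,5,6-tetramethoxy-2-(2-methoxy-3-oxo-3-phenylpropanoyl)cyclohexane-1,3-dione (formed in the flask, not isolated) | COC1C(=O)C(C(=O)C(OC)C(=O)c2ccccc2)C(=O)C(OC)C1(OC)OC | intermediate
11 | 1-(2,6-dihydroxy-3,4,5-trimethoxyphenyl)-2-methoxy-3-phenylpropane-1,3-dione (formed in the flask, not isolated) | COC(C(=O)c1ccccc1)C(=O)c1c(O)c(OC)c(OC)c(OC)c1O | intermediate
12 | 5-hydroxy-3,6,7,8-tetramethoxyflavone (5-hydroxy-3,6,7,8-tetramethoxy-2-phenyl-4H-chromen-4-one) | COc1c(OC)c(O)c2c(=O)c(OC)c(-c3ccccc3)oc2c1OC | intermediate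
13 | 3,5,6,7,8-pentamethoxyflavone (3,5,6,7,8-pentamethoxy-2-phenyl-4H-chromen-4-one) | COc1c(OC)c(OC)c2c(=O)c(OC)c(-c3ccccc3)oc2c1OC | target

**Summary**

Total step count: 7. Longest linear sequence: 6 steps (steps 1, 2, 3, 5, 6, 7); step 4 is the side branch.

Steps most likely to fail:

1. Step 6. The delocalised dienolate may be too weak a nucleophile for the hindered ester carbon, so that retro-Claisen cleavage of the trione by methoxide, or drift of the ketal to an enol ether, overtakes ring closure. Fallback by known chemistry, with ring A taken from a preformed arene: purchased pentamethoxybenzene is lithiated at its only C–H (n-BuLi, TMEDA, THF, 0 °C) and carboxylated with CO2 to 2,3,4,5,6-pentamethoxybenzoic acid F1, which (COCl)2 and catalytic DMF convert into 2,3,4,5,6-pentamethoxybenzoyl chloride F2. The lithium enolate of 5 (LiN(SiMe3)2, two equivalents of enolate per F2, THF, −78 °C) is C-acylated by F2 to give 2-methoxy-1-(2,3,4,5,6-pentamethoxyphenyl)-3-phenylpropane-1,3-dione F3. BCl3 (CH2Cl2, −78 to 0 °C) should cleave one methyl ether ortho to the aryl ketone through the carbonyl chelate to give 1-(2-hydroxy-3,4,5,6-tetramethoxyphenyl)-2-methoxy-3-phenylpropane-1,3-dione F4, and H2SO4 (cat.) in AcOH at 80 °C cyclodehydrates F4. The fallback sets out from 5 and comes back to the route at 13, so that steps 6 and 7 are both replaced.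

2. Step 5. The strongly basic terminal carbon of 8 may remove the α-hydrogen of 4 instead of adding to the ester, after which methoxide is expelled from the ketal; a second acylation at the far ester is also possible. Fallback, an aldol–oxidation sequence in place of the acylation: 4 is half-reduced with i-Bu2AlH (1 equiv, CH2Cl2, −78 °C; the α-methoxy ester gives a stable chelated hemiacetal aluminate) to methyl 2,3,3,4-tetramethoxy-5-oxopentanoate F5. The dianion 8, made from 7 as in step 5, adds to the aldehyde of F5 at −78 °C far faster than it deprotonates, giving methyl 5-hydroxy-2,3,3,4,8-pentamethoxy-7,9-dioxo-9-phenylnonanoate F6 after a cold quench. Dess–Martin periodinane (CH2Cl2, rt) oxidises F6 to the trione. The fallback sets out from 4 and 7 and comes back at 9.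

3. Step 3. Ionisation of the hemiketal, flanked by two acceptor-bearing carbons, may be too slow, so that the ketone is returned or methanol is lost toward an enol ether. Fallback, a two-step route through the enol ether: the enolate of 3 is O-methylated with a hard electrophile (Cs2CO3, MeOTf, DMF, 0 °C; C-methylation is disfavoured at the fully substituted α-carbon) to dimethyl 2,3,4-trimethoxypent-2-enedioate F7 as an alkene-isomer mixture, and base-catalysed conjugate addition of methanol (NaOMe cat., MeOH, rt) to this β-alkoxyacrylate then gives the ketal. The fallback sets out from 3 and comes back at 4.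

**Further compounds**

F1 | step 6 | 2,3,4,5,6-pentamethoxybenzoic acid | COc1c(OC)c(OC)c(C(=O)O)c(OC)c1OC
F2 | step 6 | 2,3,4,5,6-pentamethoxybenzoyl chloride | COc1c(OC)c(OC)c(C(Cl)=O)c(OC)c1OC
F3 | step 6 | 2-methoxy-1-(2,3,4,5,6-pentamethoxyphenyl)-3-phenylpropane-1,3-dione | COC(C(=O)c1ccccc1)C(=O)c1c(OC)c(OC)c(OC)c(OC)c1OC
F4 | step 6 | 1-(2-hydroxy-3,4,5,6-tetramethoxyphenyl)-2-methoxy-3-phenylpropane-1,3-dione | COC(C(=O)c1ccccc1)C(=O)c1c(O)c(OC)c(OC)c(OC)c1OC
F5 | step 5 | methyl 2,3,3,4-tetramethoxy-5-oxopentanoate | COC(=O)C(OC)C(OC)(OC)C(OC)C=O
F6 | step 5 | methyl 5-hydroxy-2,3,3,4,8-pentamethoxy-7,9-dioxo-9-phenylnonanoate | COC(=O)C(OC)C(OC)(OC)C(OC)C(O)CC(=O)C(OC)C(=O)c1ccccc1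
F7 | step 3 | dimethyl 2,3,4-trimethoxypent-2-enedioate | COC(=O)C(OC)=C(OC)C(OC)C(=O)OC
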